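J's whole charge of 40.0 mM matches Q and X together, so for an equimolar second-order reaction y/(1−y) should grow with time and with [G].

| flask | Q | X | J | G | D | remark | time |
|---|---|---|---|---|---|---|---|
| Wednesday's | 20 mM | 20 mM | 40 mM (fed, over 8.0 min) | 15 µM | 0.40 mM | run made earlier; the fed solution adds 0.50 times the starting volume |  |
| Thursday's | 20 mM | 20 mM | 40 mM (fed, over 8.0 min) | 60 µM | 0.40 mM | run made earlier; the fed solution adds 0.50 times the starting volume |  |
| flask | 20 mM | 20 mM | 40.0 mM (fed, over 8.0 min) | 30 µM | 0.40 mM | the fed solution adds 0.50 times the starting volume | 20 min |

- Wednesday's (time / min: Z / %, L / %): 1.50: 0, 0; 3.00: 2, 2; 6.00: 4, 0; 10.0: 6, 5; 20.0: 17, 8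
- Thursday's (time / min: Z / %, L / %): 4.00: 5, 3; 8.00: 18, 8; 12.0: 27, 12; 15.0: 32, 12; 20.0: 39, 18

(standard deviation of a reading: 2 percentage points)

- Z and L together, in percent of the Q and X charged together, at 20 min
- excess of Z over L in the product at 20 min
- whether the exchange between Q and X keeps pace with the reaction: how far the product's excess at 20 min gets from its value without exchange to its value with instant exchange (above 80% keeps pace, below 20% hardly takes part, else lags behind)

- G is single-handed; Q and X are mirror images of each other, charged as a racemate, each of them at the stated concentration
- charges are per starting volume, the dose included; the dosed solution carries all of it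
- an excess is the difference of the two amounts in percent of their sum
- an excess is below zero if the other one leads

At 20 min, Z and L together reach 25.0% on Wednesday and 57.0% on Thursday. That raises y/(1−y) by a factor of 3.98 for a factor of 4.00 in [G], so the rate reads as first-order in [G]. Ignoring the feed, Wednesday's reading gives this flask a half-conversion time of 30.0 min.

On this ladder the feed comes first at 8.0 min, then the asked time at 20 min, then that half-conversion time. J therefore arrives faster than it is used, and I expect y = 40.0%. No reading gives the exchange a time of its own, so I look for its rung in the excess.

Take the selectivity factor s, the ln of the fraction of Q left over the ln of the fraction of X left, with no exchange. Wednesday's last reading gives s = 2.38. With instant exchange the excess is (s−1)/(s+1) = 40.9%. Without exchange, to first order, Z/L falls to s(1−excess·y), an excess of 33.2%. Thursday's last readings give a higher s of 3.39, but each reading carries 2 percentage points, so I expect an excess between 33.2% and 40.9% and leave the pace open.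

The forecast says 40%, 38% and keeps pace: “The data are noisy, but exchange probably keeps pace.”

The flask gives 39.1%, 31.2% and hardly takes part, 5.7% of the way.

    J + G + Q → G + Z (k = 1.05 × 10⁵ /M²/min)
    J + G + X → G + L (k = 46400 /M²/min)
    Q + D ⇌ X + D, rate k3*[D]*[Q] forward; the back reaction follows from the equilibrium constant (k = 18.3 /M/min)
    J + G → E (k = 0.142 /M/min)

In this flask at 20.0 min, with 50% of Q and 72% of X left, s comes to 2.11, and Q goes to Z 6.7 times as fast as it goes to X (forward step alone), with the excess 6.8 points below the forecast. The flask with 0.12 mM of G, with 17% of its Q and 43% of its X left, gives s = 2.10, at y = 70.0% and an excess of 21.4%.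

The data stem from a simulated flask on assumed constants; noise was put on by code.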